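The constants are assumed; the run is a simulation.

You have 4 questions before you, and one quotient carries them.

    substrate + reagent + catalyst → catalyst + target (k1 = 414 L² mol⁻² s⁻¹, Ea1 = 39.0 kJ mol⁻¹)
    substrate + reagent → uncatalysed product (k2 = 8.67 × 10⁻⁴ L mol⁻¹ s⁻¹, Ea2 = 83.0 kJ mol⁻¹)
    (constants at 40 °C)

the same everywhere: substrate 20 mM; reagent 1.50 equiv; catalyst 0.23 mol%; time 5.0 h

|  | temperature |
|---|---|
| grey | 70 °C |
| blue | 55 °C |
| teal | 40 °C |

- which flask leads in amount of target, in percent of the substrate charged ("all alike" within 1.5 percentage points) (grey / blue / teal / all alike)
- how much target is there at the end, in percent of the substrate charged: grey
- how much target is there at the end, in percent of the substrate charged: blue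
- how much target is there at the end, in percent of the substrate charged: teal

- the list of constants is for 40 °C, to be carried to other temperatures by the activation energies

Both steps take one substrate and one reagent, so each rate carries the same product of those two concentrations, and the catalyst comes back from step 1 unchanged. Divide one rate by the other and that product cancels, leaving the step 1 constant times the catalyst concentration, over the step 2 constant. For teal this is 22.0; call it the route ratio, the field's selectivity factor. The quotient does not move during a run, so target and uncatalysed product grow in that proportion, and the target share of converted substrate is the ratio over one plus the ratio.

Heat changes the quotient. From teal to grey, step 2 speeds up more than step 1, by a factor of 16 against 3.7, so the ratio shrinks by a factor of 4.38. Blue sits about midway in reciprocal temperature, so there I use square roots of these factors, which is a rough step.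

Substrate and reagent fall together, so their difference stays at the reagent excess, and the summed rate integrates in closed form. The logarithm of reagent over substrate, each as a fraction of its charge, grows as the excess times the summed constant of both steps times the time. This gives the unconverted substrate at 5.0 h, and target is the share times the converted part. My reckoning, flask by flask:

- Teal: share 95.6 %, unconverted 0.943 %, target 94.7 %.
- Blue: ratio 10.5, share 91.3 %, unconverted 0.0242 %, target 91.3 %.
- Grey: ratio 5.01, share 83.4 %, unconverted <0.001 %, target 83.4 %.

Read down the rows: the share loses 12 percentage points from teal to grey, while the unconverted remainder costs teal 0.9 points. The first is larger, so I commit to teal.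

The forecast gives grey 83.4 %, blue 91 % and teal 94.7 %, and puts teal ahead. Its ground: “extra heat buys no conversion and only costs selectivity, leaving teal ahead”. We part slightly in blue, where my square root stands 0.28 points above its figure.

The simulation puts teal ahead, with grey at 83.4 %, blue at 91.0 % and teal at 94.7 %. Teal still holds 0.943 % of its substrate at 5.00 h, and after 50.0 h its target stands at 95.6 %, the level its route ratio gives as share, 95.6 %.

Take grey with 12 mM of substrate, the loading held. Its catalyst concentration falls with the substrate, so the route ratio becomes 3.01 and the share 75.1 %. That flask computes to 75.0 % target, with 0.076 % of its substrate left.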